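The route rests on cutting the benzo ring of the indole at C3a–C4 and C7–C7a. Its C4(Br)–C5H–C6H–C7(Br) edge maps onto diene carbons C2 to C5 of 2,5-dibromothiophene 1,1-dioxide, and the N1-bearing C7a–C3a bond onto the C5=C4 double bond of N-Boc-2,3-dihydropyrrole, an enecarbamate. In one operation an inverse-demand [4+2] cycloaddition joins these two precursors, SO2 is extruded and DDQ aromatizes the new six-membered ring, giving the 4,7-dibromoindoline with both bromines in place. Dehydrogenation of the five-membered ring, Boc-directed C2 chlorination, Boc removal and C3 bromination then complete the target.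

Key step: step 2

Remark: enecarbamate 4 and the silyl alkyne named in the first fallback are taken as purchasable; cycloadduct 5 is drawn as its endo isomer, and the exo isomer would give the same diene 6.

Step 1
Reactants: 1 2,5-dibromothiophene
Product: 3 2,5-dibromothiophene 1,1-dioxide, via thiophene S-oxide 2 (not isolated)
Conditions: CF3CO3H [from (CF3CO)2O and 50% aq H2O2], CH2Cl2, 0 °C to rt; product kept cold and used within days
Reagents that add atoms: trifluoroperacetic acid OOC(=O)C(F)(F)F (made in the flask from hydrogen peroxide OO and trifluoroacetic anhydride)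
Why: Peracid S-oxidation of a sulfide to the sulfone, in which the strong peracid overcomes the poor nucleophilicity of the dibrominated thiophene sulfur, the non-aromatic S-oxide 2 should be oxidized again faster than it dimerizes, and the 2,5-bromines slow self-dimerization of the sulfone.

Step 2
Reactants: 3 2,5-dibromothiophene 1,1-dioxide; 4 tert-butyl 2,3-dihydro-1H-pyrrole-1-carboxylate
Product: 7 tert-butyl 4,7-dibromoindoline-1-carboxylate, via bridged sulfone cycloadduct 5 (not isolated), via cis-fused cyclohexadiene 6 (not isolated)
Conditions: 3 (1.2 equiv, in portions), NaHCO3 (solid buffer), toluene, 80 °C, Ar sweep; then DDQ (1.3 equiv), 0 °C to rt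
Reagents that add atoms: none
Why: The electron-poor diene C2(Br)=C3–C4=C5(Br) of sulfone 3 and the electron-rich C4=C5 bond of enecarbamate 4 should combine in a concerted, suprafacial inverse-electron-demand Diels–Alder reaction to the bridged sulfone 5, which loses SO2 by thermal cheletropic extrusion to give diene 6, after which DDQ removes the C3a and C7a hydrogens (hydride abstraction, then proton loss). The closest known reaction type is the cycloaddition and SO2-extrusion benzannulation of halogenated thiophene 1,1-dioxides with alkenes, enol ethers included, followed by quinone dehydrogenation. The six-membered carbocycle is closed by intermolecular [4+2] cycloaddition that forms C3a–C4 and C7–C7a onto the existing five-membered nitrogen ring, the SO2 bridge serving only as a traceless tether. The two ring-fusion centres of 6 are set cis by suprafacial addition to the cis alkene of the five-membered ring, are racemic, and are erased by the dehydrogenation, so the endo or exo course is of no consequence. No regioselectivity is needed because the diene is symmetrical; what is needed is dehydrogenation of 6 in preference to isomerization and loss of HBr or of the carbamate nitrogen, which the vinylic position of both bromines, the buffer, the moderate temperature and the immediate DDQ treatment should secure.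

Step 3
Reactants: 7 tert-butyl 4,7-dibromoindoline-1-carboxylate
Product: 8 tert-butyl 4,7-dibromoindole-1-carboxylate
Conditions: DDQ (2.5 equiv), 1,4-dioxane, 100 °C
Reagents that add atoms: none
Why: Quinone dehydrogenation, in which DDQ abstracts hydride from the five-membered ring of the N-acylindoline and proton loss gives the aromatic indole, a known but slow conversion for carbamate-protected indolines that heat and excess oxidant should drive while the aryl bromides stay inert.

Step 4
Reactants: 8 tert-butyl 4,7-dibromoindole-1-carboxylate
Product: 10 tert-butyl 4,7-dibromo-2-chloroindole-1-carboxylate, via 2-lithioindole 9 (not isolated)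
Conditions: LiN(iPr)2 (1.3 equiv), THF, −78 °C; then C2Cl6, −78 °C to 0 °C
Reagents that add atoms: hexachloroethane ClC(Cl)(Cl)C(Cl)(Cl)Cl
Why: Directed metalation, in which the Boc carbonyl guides the non-nucleophilic amide base to the most acidic C2–H without bromine–lithium exchange at C4 or C7, followed by electrophilic chlorination of the aryllithium 9 by hexachloroethane.

Step 5
Reactants: 10 tert-butyl 4,7-dibromo-2-chloroindole-1-carboxylate
Product: 11 4,7-dibromo-2-chloro-1H-indole
Conditions: K2CO3, MeOH/THF, rt to 40 °C; product kept cold and used at once
Reagents that add atoms: none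
Why: Base-mediated methanolysis (acyl transfer) of the activated azole carbamate should release the indole under non-acidic conditions, so the acid-sensitive 2-chloroindole is not hydrolysed to the oxindole.

Step 6
Reactants: 11 4,7-dibromo-2-chloro-1H-indole
Product: 12 3,4,7-tribromo-2-chloro-1H-indole
Conditions: NBS (1.0 equiv), DMF, −20 °C to 0 °C, dark
Reagents that add atoms: N-bromosuccinimide O=C1CCC(=O)N1Br
Why: Electrophilic aromatic substitution at C3, the only strongly nucleophilic (enamine-type) position left, the dibrominated benzo ring being deactivated, so one equivalent of NBS at low temperature should brominate there alone.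

Compound list
1 | 2,5-dibromothiophene | Brc1ccc(Br)s1 | starting material
2 | 2,5-dibromothiophene 1-oxide | O=S1C(Br)=CC=C1Br | intermediate
3 | 2,5-dibromothiophene 1,1-dioxide | O=S1(=O)C(Br)=CC=C1Br | intermediate
4 | tert-butyl 2,3-dihydro-1H-pyrrole-1-carboxylate | CC(C)(C)OC(=O)N1CCC=C1 | starting material
5 | racemic tert-butyl 4,7-dibromo-8,8-dioxo-2,3,3a,4,7,7a-hexahydro-4,7-epithioindole-1-carboxylate (7-thiabicyclo[2.2.1]hept-2-ene 7,7-dioxide core, bridgehead bromines, pyrrolidine ring cis-fused and anti to the SO2 bridge) | CC(C)(C)OC(=O)N1CC[C@H]2[C@@H]1[C@@]1(Br)C=C[C@]2(Br)S1(=O)=O | intermediate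
6 | racemic cis tert-butyl 4,7-dibromo-2,3,3a,7a-tetrahydro-1H-indole-1-carboxylate (H-3a and H-7a on the same face) | CC(C)(C)OC(=O)N1CC[C@@H]2C(Br)=CC=C(Br)[C@H]12 | intermediate
7 | tert-butyl 4,7-dibromoindoline-1-carboxylate | CC(C)(C)OC(=O)N1CCc2c(Br)ccc(Br)c21 | intermediate
8 | tert-butyl 4,7-dibromoindole-1-carboxylate | CC(C)(C)OC(=O)n1ccc2c(Br)ccc(Br)c21 | intermediate
9 | tert-butyl 4,7-dibromo-2-lithioindole-1-carboxylate | [Li]c1cc2c(Br)ccc(Br)c2n1C(=O)OC(C)(C)C | intermediate
10 | tert-butyl 4,7-dibromo-2-chloroindole-1-carboxylate | CC(C)(C)OC(=O)n1c(Cl)cc2c(Br)ccc(Br)c21 | intermediate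
11 | 4,7-dibromo-2-chloro-1H-indole | Clc1cc2c(Br)ccc(Br)c2[nH]1 | intermediate
12 | 3,4,7-tribromo-2-chloro-1H-indole | Clc1[nH]c2c(Br)ccc(Br)c2c1Br | target

Total step count: 6
Longest linear sequence: 6 steps (1 to 12; compound 4 enters at step 2)

Steps most likely to fail

Step 2. The enecarbamate may be consumed by acid-triggered oligomerization before it cycloadds, or the dihydro intermediate may aromatize by expelling HBr or the carbamate nitrogen instead of being dehydrogenated. The fallback sets out from 3 and comes back at 7; it builds the arene first and closes the nitrogen ring afterwards. Sulfone 3 would be heated with tert-butyl [4-(trimethylsilyl)but-3-yn-1-yl]carbamate (chlorobenzene, 130 °C, sealed tube). The cycloadduct tert-butyl N-{2-[1,4-dibromo-7,7-dioxo-3-(trimethylsilyl)-7-thiabicyclo[2.2.1]hepta-2,5-dien-2-yl]ethyl}carbamate F1 should lose SO2 at once to give tert-butyl N-{2-[3,6-dibromo-2-(trimethylsilyl)phenyl]ethyl}carbamate F2, with no oxidant needed and nothing to eliminate. Ipso-iododesilylation with ICl (CH2Cl2, 0 °C) should give tert-butyl N-[2-(3,6-dibromo-2-iodophenyl)ethyl]carbamate F3. An intramolecular Goldberg amidation (CuI, N,N'-dimethylethylenediamine, Cs2CO3, toluene, 80 °C), selective for the C–I bond over both C–Br bonds, should then close the five-membered ring to 7.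

Step 3. Hydride abstraction from the electron-poor, carbamate-deactivated indoline may be too slow, so that thermal Boc loss and decomposition compete. The fallback sets out from 7 and comes back at 8; it oxidizes the free amine instead. Acidolysis (CF3CO2H, CH2Cl2, rt) should give 4,7-dibromoindoline F4, whose free N–H indoline is dehydrogenated readily by activated MnO2 (CH2Cl2, rt) to 4,7-dibromo-1H-indole F5. Boc2O with catalytic 4-dimethylaminopyridine in MeCN should then return 8.

Step 4. The 2-lithio species may equilibrate to ring-metalated positions next to bromine, with loss of LiBr or halogen migration, or undergo N-to-C2 Boc transfer before it meets the chlorinating agent. The fallback sets out from 8 and comes back at 10; it traps the anion as it forms and makes the C–Cl bond from a C–B bond. LiN(iPr)2 would be added to a mixture of 8 and B(OiPr)3 in THF at 0 °C (in situ quench), and mild acidic work-up should give [4,7-dibromo-1-(tert-butoxycarbonyl)indol-2-yl]boronic acid F6. Copper-catalysed chlorodeboronation (NCS, CuCl catalyst, MeCN, rt to 50 °C) should then give 10.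

Further compounds
F1 | step 2 | racemic tert-butyl N-{2-[1,4-dibromo-7,7-dioxo-3-(trimethylsilyl)-7-thiabicyclo[2.2.1]hepta-2,5-dien-2-yl]ethyl}carbamate | C[Si](C)(C)C1=C(CCNC(=O)OC(C)(C)C)[C@@]2(Br)C=C[C@]1(Br)S2(=O)=O
F2 | step 2 | tert-butyl N-{2-[3,6-dibromo-2-(trimethylsilyl)phenyl]ethyl}carbamate | C[Si](C)(C)c1c(Br)ccc(Br)c1CCNC(=O)OC(C)(C)C
F3 | step 2 | tert-butyl N-[2-(3,6-dibromo-2-iodophenyl)ethyl]carbamate | Ic1c(Br)ccc(Br)c1CCNC(=O)OC(C)(C)C
F4 | step 3 | 4,7-dibromoindoline | Brc1ccc(Br)c2NCCc12
F5 | step 3 | 4,7-dibromo-1H-indole | Brc1ccc(Br)c2[nH]ccc12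
F6 | step 4 | [4,7-dibromo-1-(tert-butoxycarbonyl)indol-2-yl]boronic acid | CC(C)(C)OC(=O)n1c(B(O)O)cc2c(Br)ccc(Br)c21
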